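**Plan**

1. Carotenoid numbering is used: ring A is the end ring without oxygen (C1–C6, chain C7–C15), ring B the hydroxylated ring (C1'–C6', chain C7'–C15'). The retrosynthesis cuts O–Si, then C14–C15 together with C13–CH3, giving a C18 terminal alkyne (C13≡C14, ring A) and a C21 (E)-alkenyl bromide (Br on C15, ring B). Each half is cut again at C10–C11/C9–CH3, and the ring B half also at C14'–C15'/C13'–CH3, back to one C13 enyne.
2. Enabling feature: every C(CH3)=CH unit of the chain (C9=C10, C13=C14 and their primed twins) is the syn adduct of CH3–Al to a terminal alkyne, and C13(CH3)=C14 lies directly on the C14–C15 single bond. Methyl group, E geometry and fragment union can therefore be delivered in one flask. Rings A and B (isolated trisubstituted C4=C5, doubly allylic C6–H) are inert to neutral organoalane/palladium conditions.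
3. Forward order: enone 1 → (R)-allylic alcohol → but-2-ynyl ether → [2,3]-Wittig shift → Meyer–Schuster shift to (S)-α-ionone 7 → enyne 9, common to both halves. No ring is formed; both six-membered rings come from 1.
4. Ring A half: 9 plus the C4 bromoenyne 15 gives alkyne 18. Ring B half: 9 → C3 ketone → C3 alcohol → silyl ether → two chain extensions → bromide 26. Then 18 + 26 → 28 → 29.
5. Stereochemistry: one oxazaborolidine reduction sets C–O in 2, and the suprafacial [2,3] shift relays it to C6 and C6'. C3' comes from a second, catalyst-controlled reduction. All chain alkenes are E through syn carbometalation, anti addition of IBr to acetylene and stereoretentive couplings.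

Key step: step 16

Remark: enone 1 is taken as a catalogue compound; the carbinol carbon of 6 forms as both epimers, which converge in step 4, so it carries no descriptor.

**Route**

Step 1
Reactants: 1 2,4,4-trimethylcyclohex-2-en-1-one
Product: 2 (1R)-2,4,4-trimethylcyclohex-2-en-1-ol
Conditions: (S)-tetrahydro-1-methyl-3,3-diphenyl-1H,3H-pyrrolo[1,2-c][1,3,2]oxazaborole (10 mol%), BH3·SMe2, THF, −20 °C; MeOH, aqueous work-up
Reagents that add atoms: none
Why: Corey–Bakshi–Shibata reduction; the boron-bound ketone turns its 2-methylalkenyl flank (the large group) away from the catalyst and hydride is delivered within the complex to one face, which should set the carbinol carbon as R.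

Step 2
Reactants: 2 (1R)-2,4,4-trimethylcyclohex-2-en-1-ol; 3 1-bromobut-2-yne
Product: 4 (6R)-6-(but-2-yn-1-yloxy)-1,3,3-trimethylcyclohex-1-ene
Conditions: NaH, Bu4NI (cat.), THF/DMF, 0 to 23 °C
Reagents that add atoms: none
Why: Williamson ether synthesis of the alkoxide with a reactive propargylic bromide; the carbinol centre is not touched.

Step 3
Reactants: 4 (6R)-6-(but-2-yn-1-yloxy)-1,3,3-trimethylcyclohex-1-ene
Product: 6 1-[(1S)-2,6,6-trimethylcyclohex-2-en-1-yl]but-2-yn-1-ol as both carbinol epimers, via lithiated ether 5 (not isolated)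
Conditions: n-BuLi, THF, −78 to −30 °C; H2O
Reagents that add atoms: none
Why: [2,3]-Wittig rearrangement; the propargylic α-oxy carbanion bonds to the ring =CH carbon on the face from which the pseudoaxial C–O bond leaves (suprafacial, five-membered envelope), so the C–O configuration of 4 should become the S configuration of the new ring centre (later C6) while the double bond moves to C4=C5.

Step 4
Reactants: 6 1-[(1S)-2,6,6-trimethylcyclohex-2-en-1-yl]but-2-yn-1-ol
Product: 7 (S)-α-ionone [(3E)-4-[(1S)-2,6,6-trimethylcyclohex-2-en-1-yl]but-3-en-2-one]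
Conditions: OV(OSiPh3)3 (5 mol%), toluene, 80 °C
Reagents that add atoms: none
Why: Meyer–Schuster rearrangement through a propargyl vanadate that shifts [3,3] to an allenyl vanadate and is protonated at C8; the neutral conditions spare C6, both carbinol epimers converge, and the conjugated E enone is the thermodynamic product.

Step 5
Reactants: 7 (S)-α-ionone
Product: 9 (6S)-6-[(1E)-but-1-en-3-yn-1-yl]-1,5,5-trimethylcyclohex-1-ene, via enol phosphate 8 (not isolated)
Conditions: LiN(i-Pr)2 (1.05 equiv), THF, −78 °C; ClP(O)(OEt)2; LiN(i-Pr)2 (2.2 equiv), −78 to 0 °C; H2O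
Reagents that add atoms: none
Why: enol phosphate route from a methyl ketone to a terminal alkyne (kinetic deprotonation at CH3, O-phosphorylation, base-induced β-elimination of diethyl phosphate); the cross-conjugated enolate forms faster than the C6 anion and the alkyne stays deprotonated until work-up, so C6 should keep its configuration.

Step 6
Reactants: 10 acetylene; 11 iodine monobromide
Product: 12 (E)-1-bromo-2-iodoethene
Conditions: 48% aqueous HBr, 0 °C
Reagents that add atoms: none
Why: electrophilic anti addition of I–Br across the triple bond (halogenation of an alkyne) should give the E dihalide.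

Step 7
Reactants: 12 (E)-1-bromo-2-iodoethene; 13 ethynyl(trimethyl)silane
Product: 15 [(3E)-4-bromobut-3-en-1-yn-1-yl](trimethyl)silane, via alkynylzinc bromide 14 (not isolated)
Conditions: 13, n-BuLi, THF, −78 °C; ZnBr2, 0 °C; then 12, Pd(PPh3)4 (2 mol%), THF, 0 to 23 °C
Reagents that add atoms: none
Why: Negishi alkynylation; zerovalent palladium inserts into the C–I bond much faster than into C–Br and the coupling retains the E geometry.

Step 8
Reactants: 9 (6S)-6-[(1E)-but-1-en-3-yn-1-yl]-1,5,5-trimethylcyclohex-1-ene; 15 [(3E)-4-bromobut-3-en-1-yn-1-yl](trimethyl)silane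
Product: 17 trimethyl{(3E,5E,7E)-6-methyl-8-[(1S)-2,6,6-trimethylcyclohex-2-en-1-yl]octa-3,5,7-trien-1-yn-1-yl}silane, via alkenylalane 16 (not isolated)
Conditions: Me3Al (2 equiv), Cp2ZrCl2 (25 mol%), ClCH2CH2Cl, 23 °C; evaporate; then 15, Pd2(dba)3 (2.5 mol%), P(2-furyl)3 (10 mol%), ZnCl2 (30 mol%), THF/DMF, 23 °C
Reagents that add atoms: trimethylaluminium, C[Al](C)C
Why: zirconium-catalysed methylalumination (Negishi carboalumination) adds CH3 and Al syn to C9≡C10 with Al on the terminal carbon, and the palladium/zinc-catalysed alkenyl–alkenyl Negishi coupling with 15 retains both geometries, so the 9E,11E diene should result.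

Step 9
Reactants: 17 the silylated trienyne
Product: 18 (6S)-1,5,5-trimethyl-6-[(1E,3E,5E)-3-methylocta-1,3,5-trien-7-yn-1-yl]cyclohex-1-ene
Conditions: K2CO3 (cat.), MeOH/THF, 23 °C
Reagents that add atoms: none
Why: methanolysis of the alkynyl C–Si bond (protodesilylation); the conditions are far too weakly basic to touch C6–H.

Step 10
Reactants: 9 (6S)-6-[(1E)-but-1-en-3-yn-1-yl]-1,5,5-trimethylcyclohex-1-ene
Product: 19 (4S)-4-[(1E)-but-1-en-3-yn-1-yl]-3,5,5-trimethylcyclohex-2-en-1-one
Conditions: Rh2(cap)4 (cap = caprolactamate, 1 mol%), t-BuOOH (70% in water, 5 equiv), ClCH2CH2Cl, 40 °C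
Reagents that add atoms: tert-butyl hydroperoxide, CC(C)(C)OO
Why: radical allylic oxidation (the tert-butylperoxy radical abstracts an allylic hydrogen and the mixed peroxide collapses to the enone); the ring C3 methylene is the only unhindered secondary allylic C–H, whereas the tertiary C6–H is screened by the C1 gem-dimethyl group and the C5 methyl.

Step 11
Reactants: 19 (4S)-4-[(1E)-but-1-en-3-yn-1-yl]-3,5,5-trimethylcyclohex-2-en-1-one
Product: 20 (1S,4S)-4-[(1E)-but-1-en-3-yn-1-yl]-3,5,5-trimethylcyclohex-2-en-1-ol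
Conditions: (R)-tetrahydro-1-methyl-3,3-diphenyl-1H,3H-pyrrolo[1,2-c][1,3,2]oxazaborole (20 mol%), catecholborane, toluene, −78 °C
Reagents that add atoms: none
Why: Corey–Bakshi–Shibata reduction under catalyst control; the C4=C5 alkene flank acts as the large group, so the (R)-catalyst should deliver hydride to the face that makes the carbinol carbon S (hydroxyl trans to the C6 side chain), and catecholborane at −78 °C leaves the alkyne alone.

Step 12
Reactants: 20 (1S,4S)-4-[(1E)-but-1-en-3-yn-1-yl]-3,5,5-trimethylcyclohex-2-en-1-ol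
Product: 21 tert-butyl{[(1S,4S)-4-[(1E)-but-1-en-3-yn-1-yl]-3,5,5-trimethylcyclohex-2-en-1-yl]oxy}dimethylsilane
Conditions: TBSCl, imidazole, DMF, 23 °C
Reagents that add atoms: tert-butyl(chloro)dimethylsilane, CC(C)(C)[Si](C)(C)Cl
Why: silylation of the secondary allylic alcohol removes the acidic O–H before the organoalane steps.

Step 13
Reactants: 21 the silyl ether enyne; 15 [(3E)-4-bromobut-3-en-1-yn-1-yl](trimethyl)silane
Product: 23 tert-butyl(dimethyl){[(1S,4S)-3,5,5-trimethyl-4-[(1E,3E,5E)-3-methyl-8-(trimethylsilyl)octa-1,3,5-trien-7-yn-1-yl]cyclohex-2-en-1-yl]oxy}silane, via alkenylalane 22 (not isolated)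
Conditions: Me3Al (2 equiv), Cp2ZrCl2 (25 mol%), ClCH2CH2Cl, 23 °C; evaporate; then 15, Pd2(dba)3 (2.5 mol%), P(2-furyl)3 (10 mol%), ZnCl2 (30 mol%), THF/DMF, 23 °C
Reagents that add atoms: trimethylaluminium, C[Al](C)C
Why: the same methylalumination/Negishi coupling as in step 8 should set 9'E and 11'E; the allylic silyl ether is not ionised by the alane at 23 °C.

Step 14
Reactants: 23 the doubly silylated trienyne
Product: 24 tert-butyl(dimethyl){[(1S,4S)-3,5,5-trimethyl-4-[(1E,3E,5E)-3-methylocta-1,3,5-trien-7-yn-1-yl]cyclohex-2-en-1-yl]oxy}silane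
Conditions: K2CO3 (cat.), MeOH/THF, 23 °C
Reagents that add atoms: none
Why: protodesilylation of the alkynylsilane by methoxide; the O–Si bond of the hindered silyl ether is stable to these conditions.

Step 15
Reactants: 24 the silyl ether trienyne; 12 (E)-1-bromo-2-iodoethene
Product: 26 {[(1S,4S)-4-[(1E,3E,5E,7E,9E)-10-bromo-3,7-dimethyldeca-1,3,5,7,9-pentaen-1-yl]-3,5,5-trimethylcyclohex-2-en-1-yl]oxy}(tert-butyl)dimethylsilane, via alkenylalane 25 (not isolated)
Conditions: Me3Al (2 equiv), Cp2ZrCl2 (25 mol%), ClCH2CH2Cl, 23 °C; evaporate; then 12 (2 equiv), Pd(PPh3)4 (5 mol%), ZnCl2 (30 mol%), THF/DMF, 0 to 23 °C, dark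
Reagents that add atoms: trimethylaluminium, C[Al](C)C
Why: methylalumination sets 13'E, and the Negishi coupling should take place only at the C–I bond of 12 (faster oxidative addition than at C–Br), which leaves the bromide on C15 for the key step.

Step 16
Reactants: 18 the ring A C18 alkyne; 26 the ring B C21 bromide
Product: 28 tert-butyldimethylsilyl ether of (3S,6S,6'S)-ε,ε-caroten-3-ol, via alkenylalane 27 (not isolated)
Conditions: 18, Me3Al (2 equiv), Cp2ZrCl2 (25 mol%), ClCH2CH2Cl, 23 °C; evaporate; then 26, Pd2(dba)3 (2.5 mol%), P(2-furyl)3 (10 mol%), ZnCl2 (30 mol%), THF/DMF, 23 °C, dark, argon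
Reagents that add atoms: trimethylaluminium, C[Al](C)C
Why: Cp2ZrCl2 and Me3Al generate a methylzirconium species that adds CH3 and metal syn across the terminal C13≡C14 triple bond of 18 with the metal on the terminal carbon C14, and exchange with aluminium gives alane 27; zerovalent palladium inserts into the C15–Br bond of 26 with retention, the alkenyl group passes from aluminium through zinc to palladium, and reductive elimination forms the C14–C15 bond. The closest known reaction type is the one-pot zirconium-catalysed methylalumination of a conjugated enyne followed by palladium- and zinc-catalysed alkenyl–alkenyl Negishi coupling, an established way to assemble all-E oligoenes. No ring is closed and no stereocentre is formed; the new stereo-element is the E geometry of C13=C14, fixed by the syn addition, while the E geometry of C15=C15' is carried over unchanged from 26. The step needs carbometalation of the alkyne only, methyl on the inner carbon, and coupling without scrambling of the nonaene or of C6 and C6'. The substrate secures this because the C13≡C14–H unit is its only terminal alkyne (the trisubstituted C4=C5 ring alkenes and the internal chain alkenes do not insert), the conjugated enyne directs the metal to the terminal carbon, and the neutral conditions at 23 °C leave the doubly allylic C6–H bonds and the silyl ether untouched.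

Step 17
Reactants: 28 the silyl ether of the target
Product: 29 (3S,6S,6'S)-ε,ε-caroten-3-ol
Conditions: Bu4NF, THF, 0 to 23 °C, dark
Reagents that add atoms: none
Why: fluoride-induced cleavage of the O–Si bond (desilylation); the conditions are mild enough for the polyene and for the allylic alcohol, and the carbinol centre is not involved.

**Compound list**

1 | 2,4,4-trimethylcyclohex-2-en-1-one | CC1=CC(C)(C)CCC1=O | starting material
2 | (1R)-2,4,4-trimethylcyclohex-2-en-1-ol | O[C@@H]1CCC(C)(C)C=C1C | intermediate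
3 | 1-bromobut-2-yne | CC#CCBr | starting material
4 | (6R)-6-(but-2-yn-1-yloxy)-1,3,3-trimethylcyclohex-1-ene | CC#CCO[C@@H]1CCC(C)(C)C=C1C | intermediate
5 | lithiated ether (lithium on the O–CH carbon of 4; formed in the flask) | CC#CC([Li])O[C@@H]1CCC(C)(C)C=C1C | intermediate
6 | 1-[(1S)-2,6,6-trimethylcyclohex-2-en-1-yl]but-2-yn-1-ol (both carbinol epimers) | CC#CC(O)[C@@H]1C(C)=CCCC1(C)C | intermediate
7 | (S)-α-ionone, (3E)-4-[(1S)-2,6,6-trimethylcyclohex-2-en-1-yl]but-3-en-2-one | CC(=O)/C=C/[C@@H]1C(C)=CCCC1(C)C | intermediate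
8 | diethyl (3E)-4-[(1S)-2,6,6-trimethylcyclohex-2-en-1-yl]buta-1,3-dien-2-yl phosphate (formed in the flask) | C=C(OP(=O)(OCC)OCC)/C=C/[C@@H]1C(C)=CCCC1(C)C | intermediate
9 | (6S)-6-[(1E)-but-1-en-3-yn-1-yl]-1,5,5-trimethylcyclohex-1-ene | C#C/C=C/[C@@H]1C(C)=CCCC1(C)C | intermediate
10 | acetylene | C#C | starting material
11 | iodine monobromide | IBr | starting material
12 | (E)-1-bromo-2-iodoethene | Br/C=C/I | intermediate
13 | ethynyl(trimethyl)silane | C#C[Si](C)(C)C | starting material
14 | bromo[(trimethylsilyl)ethynyl]zinc (formed in the flask) | C[Si](C)(C)C#C[Zn]Br | intermediate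
15 | [(3E)-4-bromobut-3-en-1-yn-1-yl](trimethyl)silane | C[Si](C)(C)C#C/C=C/Br | intermediate
16 | dimethyl{(1E,3E)-2-methyl-4-[(1S)-2,6,6-trimethylcyclohex-2-en-1-yl]buta-1,3-dien-1-yl}alumane (formed in the flask) | C[Al](C)/C=C(C)/C=C/[C@@H]1C(C)=CCCC1(C)C | intermediate
17 | trimethyl{(3E,5E,7E)-6-methyl-8-[(1S)-2,6,6-trimethylcyclohex-2-en-1-yl]octa-3,5,7-trien-1-yn-1-yl}silane | C[Si](C)(C)C#C/C=C/C=C(C)/C=C/[C@@H]1C(C)=CCCC1(C)C | intermediate
18 | (6S)-1,5,5-trimethyl-6-[(1E,3E,5E)-3-methylocta-1,3,5-trien-7-yn-1-yl]cyclohex-1-ene | C#C/C=C/C=C(C)/C=C/[C@@H]1C(C)=CCCC1(C)C | intermediate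
19 | (4S)-4-[(1E)-but-1-en-3-yn-1-yl]-3,5,5-trimethylcyclohex-2-en-1-one | C#C/C=C/[C@@H]1C(C)=CC(=O)CC1(C)C | intermediate
20 | (1S,4S)-4-[(1E)-but-1-en-3-yn-1-yl]-3,5,5-trimethylcyclohex-2-en-1-ol (hydroxyl trans to the side chain) | C#C/C=C/[C@@H]1C(C)=C[C@@H](O)CC1(C)C | intermediate
21 | tert-butyl{[(1S,4S)-4-[(1E)-but-1-en-3-yn-1-yl]-3,5,5-trimethylcyclohex-2-en-1-yl]oxy}dimethylsilane | C#C/C=C/[C@@H]1C(C)=C[C@@H](O[Si](C)(C)C(C)(C)C)CC1(C)C | intermediate
22 | {(1E,3E)-4-[(1S,4S)-4-{[tert-butyl(dimethyl)silyl]oxy}-2,6,6-trimethylcyclohex-2-en-1-yl]-2-methylbuta-1,3-dien-1-yl}(dimethyl)alumane (formed in the flask) | C[Al](C)/C=C(C)/C=C/[C@@H]1C(C)=C[C@@H](O[Si](C)(C)C(C)(C)C)CC1(C)C | intermediate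
23 | tert-butyl(dimethyl){[(1S,4S)-3,5,5-trimethyl-4-[(1E,3E,5E)-3-methyl-8-(trimethylsilyl)octa-1,3,5-trien-7-yn-1-yl]cyclohex-2-en-1-yl]oxy}silane | C[Si](C)(C)C#C/C=C/C=C(C)/C=C/[C@@H]1C(C)=C[C@@H](O[Si](C)(C)C(C)(C)C)CC1(C)C | intermediate
24 | tert-butyl(dimethyl){[(1S,4S)-3,5,5-trimethyl-4-[(1E,3E,5E)-3-methylocta-1,3,5-trien-7-yn-1-yl]cyclohex-2-en-1-yl]oxy}silane | C#C/C=C/C=C(C)/C=C/[C@@H]1C(C)=C[C@@H](O[Si](C)(C)C(C)(C)C)CC1(C)C | intermediate
25 | {(1E,3E,5E,7E)-8-[(1S,4S)-4-{[tert-butyl(dimethyl)silyl]oxy}-2,6,6-trimethylcyclohex-2-en-1-yl]-2,6-dimethylocta-1,3,5,7-tetraen-1-yl}(dimethyl)alumane (formed in the flask) | C[Al](C)/C=C(C)/C=C/C=C(C)/C=C/[C@@H]1C(C)=C[C@@H](O[Si](C)(C)C(C)(C)C)CC1(C)C | intermediate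
26 | {[(1S,4S)-4-[(1E,3E,5E,7E,9E)-10-bromo-3,7-dimethyldeca-1,3,5,7,9-pentaen-1-yl]-3,5,5-trimethylcyclohex-2-en-1-yl]oxy}(tert-butyl)dimethylsilane | Br/C=C/C=C(C)/C=C/C=C(C)/C=C/[C@@H]1C(C)=C[C@@H](O[Si](C)(C)C(C)(C)C)CC1(C)C | intermediate
27 | {(1E,3E,5E,7E)-2,6-dimethyl-8-[(1S)-2,6,6-trimethylcyclohex-2-en-1-yl]octa-1,3,5,7-tetraen-1-yl}(dimethyl)alumane (formed in the flask) | C[Al](C)/C=C(C)/C=C/C=C(C)/C=C/[C@@H]1C(C)=CCCC1(C)C | intermediate
28 | tert-butyldimethylsilyl ether of all-E (3S,6S,6'S)-ε,ε-caroten-3-ol | CC1=CCCC(C)(C)[C@@H]1/C=C/C(C)=C/C=C/C(C)=C/C=C/C=C(C)/C=C/C=C(C)/C=C/[C@@H]1C(C)=C[C@@H](O[Si](C)(C)C(C)(C)C)CC1(C)C | intermediate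
29 | all-E (3S,6S,6'S)-ε,ε-caroten-3-ol (hydroxylated ring = ring B of the text) | CC1=CCCC(C)(C)[C@@H]1/C=C/C(C)=C/C=C/C(C)=C/C=C/C=C(C)/C=C/C=C(C)/C=C/[C@@H]1C(C)=C[C@@H](O)CC1(C)C | target

**Step count and risks**

Total step count: 17. Longest linear sequence: 13 steps (1, 2, 3, 4, 5, 10, 11, 12, 13, 14, 15, 16, 17).

Step 10. What may go wrong: hydrogen abstraction at the doubly allylic C6–H, or addition of peroxy radicals to the conjugated enyne, competes with oxidation at C3, and the enone formed may epimerise at C6. The fallback sets out from 7 and comes back at 21; it moves the oxidation to the ketone-protected ionone, the substrate class on which this oxidation is best established. Ketalisation of 7 (ethylene glycol, HC(OEt)3, TsOH cat., 23 °C) should give the dioxolane F1. Allylic oxidation (t-BuOOH, Rh2(cap)4) should give the ring enone F2. Reduction as in step 11 should give the trans alcohol F3, and silylation (TBSCl, imidazole) the silyl ether F4. Ketal hydrolysis (PPTS, acetone/water) should give the silyloxy ionone F5. The sequence of step 5, through the enol phosphate F6, then leads to 21.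

Step 3. What may go wrong: bond formation at the ring carbon next to the quaternary centre is slow, so that [1,2]-shift, elimination or propargyl–allenyl isomerisation of the lithiated ether takes over. The fallback sets out from 2 and comes back at 9; it replaces the carbanion shift by a thermal Johnson–Claisen rearrangement ([3,3], same suprafacial chirality transfer). Heating 2 with triethyl orthoacetate and catalytic propionic acid (140 °C) should form the ketene acetal F7, which rearranges in the flask to the ester F8. i-Bu2AlH (−78 °C) should give the aldehyde F9, and HC≡CMgBr the propargylic alcohol F10. Mesylation (MsCl, Et3N) to the mesylate F11 and anti elimination with DBU should give the E enyne 9. This also bypasses steps 4 and 5.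

Step 11. What may go wrong: poor facial selectivity, because the hydride has to enter on the ring face that also carries the C6 side chain, so catalyst and substrate preferences may oppose each other.

**Further compounds**

F1 | step 10 | 2-methyl-2-{(E)-2-[(1S)-2,6,6-trimethylcyclohex-2-en-1-yl]ethenyl}-1,3-dioxolane | CC1(/C=C/[C@@H]2C(C)=CCCC2(C)C)OCCO1
F2 | step 10 | (4S)-3,5,5-trimethyl-4-[(E)-2-(2-methyl-1,3-dioxolan-2-yl)ethenyl]cyclohex-2-en-1-one | CC1(/C=C/[C@@H]2C(C)=CC(=O)CC2(C)C)OCCO1
F3 | step 10 | (1S,4S)-3,5,5-trimethyl-4-[(E)-2-(2-methyl-1,3-dioxolan-2-yl)ethenyl]cyclohex-2-en-1-ol | CC1(/C=C/[C@@H]2C(C)=C[C@@H](O)CC2(C)C)OCCO1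
F4 | step 10 | tert-butyl(dimethyl){[(1S,4S)-3,5,5-trimethyl-4-[(E)-2-(2-methyl-1,3-dioxolan-2-yl)ethenyl]cyclohex-2-en-1-yl]oxy}silane | CC1(/C=C/[C@@H]2C(C)=C[C@@H](O[Si](C)(C)C(C)(C)C)CC2(C)C)OCCO1
F5 | step 10 | (3E)-4-[(1S,4S)-4-{[tert-butyl(dimethyl)silyl]oxy}-2,6,6-trimethylcyclohex-2-en-1-yl]but-3-en-2-one | CC(=O)/C=C/[C@@H]1C(C)=C[C@@H](O[Si](C)(C)C(C)(C)C)CC1(C)C
F6 | step 10 | diethyl (3E)-4-[(1S,4S)-4-{[tert-butyl(dimethyl)silyl]oxy}-2,6,6-trimethylcyclohex-2-en-1-yl]buta-1,3-dien-2-yl phosphate | C=C(OP(=O)(OCC)OCC)/C=C/[C@@H]1C(C)=C[C@@H](O[Si](C)(C)C(C)(C)C)CC1(C)C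
F7 | step 3 | (6R)-6-[(1-ethoxyethenyl)oxy]-1,3,3-trimethylcyclohex-1-ene | C=C(OCC)O[C@@H]1CCC(C)(C)C=C1C
F8 | step 3 | ethyl [(1S)-2,6,6-trimethylcyclohex-2-en-1-yl]acetate | CCOC(=O)C[C@@H]1C(C)=CCCC1(C)C
F9 | step 3 | [(1S)-2,6,6-trimethylcyclohex-2-en-1-yl]acetaldehyde | O=CC[C@@H]1C(C)=CCCC1(C)C
F10 | step 3 | 1-[(1S)-2,6,6-trimethylcyclohex-2-en-1-yl]but-3-yn-2-ol (both carbinol epimers) | C#CC(O)C[C@@H]1C(C)=CCCC1(C)C
F11 | step 3 | 1-[(1S)-2,6,6-trimethylcyclohex-2-en-1-yl]but-3-yn-2-yl methanesulfonate | C#CC(OS(C)(=O)=O)C[C@@H]1C(C)=CCCC1(C)C
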